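**Plan**
Retrosynthesis: ring C is opened at C3-C4 together with the C2-H bond (retro-hydroacylation), which leads back to an achiral 2-(1-arylvinyloxy)benzaldehyde. Next the formyl carbon is cut (to an aryl bromide), then the =CH2 carbon C3 (to an aryl ester), the ester C-O bond, and last the furan ring at C3a'-C3' and O1'-C2' (to an ortho-iodophenol and an aryl alkyne).
Enabling feature: in ring C, C2 carries O1, the benzofuranyl group and one H, C3 is a bare CH2, and the C4 carbonyl sits on ring A ortho to O1. Ring C is therefore the formal adduct of a ring A formyl C-H bond across a 1,1-disubstituted enol ether C2=C3 that O1 already ties to ring A.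
Forward order: the furan ring of the benzofuran is made first, the two halves are joined as an ester, the ester C=O becomes C=CH2, the bromide becomes the aldehyde, and ring C is closed last.
Stereochemistry: the single stereocentre C2 (S) comes from catalyst-controlled hydride delivery to one face of the enol ether in the last step, and nothing follows that could racemise it.

Key step: step 6

Assumption: the hand of DTBM-SEGPHOS that leads to the (S) product on this substrate class cannot be derived with certainty; it is assigned by a small test run.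

Step 1
Reactants: 1 methyl 4-hydroxy-3-iodobenzoate; 2 1-ethynyl-4-methoxybenzene
Product: 4 methyl 2-(4-methoxyphenyl)-1-benzofuran-5-carboxylate, via alkynylphenol 3 (not isolated)
Conditions: PdCl2(PPh3)2 (3 mol %), CuI (5 mol %), Et3N, DMF, 25 to 70 °C, argon
Reagents that add atoms: none
Why: Sonogashira coupling at the C-I bond is followed in the same pot by 5-endo-dig attack of the ortho phenol on the metal-activated alkyne, a standard heteroannulation to 2-arylbenzofurans that tolerates the ester.

Step 2
Reactants: 4 methyl 2-(4-methoxyphenyl)-1-benzofuran-5-carboxylate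
Product: 5 2-(4-methoxyphenyl)-1-benzofuran-5-carboxylic acid
Conditions: LiOH·H2O, THF/MeOH/H2O, 50 °C; then 1 M HCl to pH 2
Reagents that add atoms: lithium hydroxide, [Li+].[OH-]
Why: This is an ordinary ester saponification by acyl-oxygen cleavage, to which the benzofuran and the aryl methyl ether are inert.

Step 3
Reactants: 5 2-(4-methoxyphenyl)-1-benzofuran-5-carboxylic acid; 6 2-bromo-5-methoxyphenol
Product: 7 2-bromo-5-methoxyphenyl 2-(4-methoxyphenyl)-1-benzofuran-5-carboxylate
Conditions: DCC, DMAP (cat.), CH2Cl2, 0 °C to rt
Reagents that add atoms: none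
Why: In this Steglich esterification DMAP relays the O-acylisourea to the weakly nucleophilic ortho-bromophenol, and no other acyl acceptor is present.

Step 4
Reactants: 7 2-bromo-5-methoxyphenyl 2-(4-methoxyphenyl)-1-benzofuran-5-carboxylate
Product: 8 5-[1-(2-bromo-5-methoxyphenoxy)ethenyl]-2-(4-methoxyphenyl)-1-benzofuran
Conditions: Cp2TiMe2 (2.5 equiv), toluene, 70 °C, dark; hexane, filtration through basic Al2O3
Reagents that add atoms: dimethyltitanocene Cp2TiMe2, C[Ti+2]C.[CH-]1C=CC=C1.[CH-]1C=CC=C1
Why: In this Petasis methylenation the thermally formed titanium methylidene exchanges the ester C=O for C=CH2 by [2+2] addition and cycloreversion driven by the Ti=O bond, a change well precedented for aryl benzoates and mild enough to spare the aryl bromide, the benzofuran and the acid-labile enol ether.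

Step 5
Reactants: 8 5-[1-(2-bromo-5-methoxyphenoxy)ethenyl]-2-(4-methoxyphenyl)-1-benzofuran
Product: 11 4-methoxy-2-({1-[2-(4-methoxyphenyl)-1-benzofuran-5-yl]ethenyl}oxy)benzaldehyde, via aryllithium 9 (not isolated), via lithium hemiaminal alkoxide 10 (not isolated)
Conditions: n-BuLi (1.05 equiv), THF, -78 °C; DMF, -78 to 0 °C; H2O
Reagents that add atoms: N,N-dimethylformamide, CN(C)C=O
Why: Bromine-lithium exchange at -78 °C is faster than any deprotonation or addition to the enol ether, and Bouveault-type formylation of the aryllithium with DMF releases the aldehyde on a basic aqueous quench that leaves the enol ether intact.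

Step 6
Reactants: 11 4-methoxy-2-({1-[2-(4-methoxyphenyl)-1-benzofuran-5-yl]ethenyl}oxy)benzaldehyde
Product: 12 (2S)-7-methoxy-2-[2-(4-methoxyphenyl)-1-benzofuran-5-yl]-2,3-dihydro-4H-chromen-4-one
Conditions: [Rh(cod)Cl]2 (2.5 mol %), DTBM-SEGPHOS (5 mol %, whichever enantiomer gives 12), NaB[3,5-(CF3)2C6H3]4 (5 mol %), THF, 60 °C, argon
Reagents that add atoms: none
Why: Proposed new method: the cationic monovalent rhodium bisphosphine complex should add oxidatively into the formyl C-H bond of 11 (O1 can hold the acyl hydride of trivalent rhodium in a five-membered chelate and so slow decarbonylation), bind the tethered C2=C3 bond, pass hydride to C2 with rhodium going to the unsubstituted C3, and form the C3-C4 bond by reductive elimination from the seven-membered acyl alkyl rhodacycle. The closest known reaction type is the enantioselective rhodium-catalysed intramolecular hydroacylation of 1,1-disubstituted alkenes, shown for ortho-allylbenzaldehydes (six-membered 3-substituted tetralones) and for N-vinylindole-2-carboxaldehydes (the heteroatom-bearing alkene carbon becomes the stereocentre), whereas an aryl 1-arylvinyl ether closing to a 2-arylchroman-4-one has not been shown. Ring C, the only ring formed, closes in a formal 6-endo-trig mode. The only new stereocentre, C2, is set in the hydride insertion, where the twofold-symmetric chiral pocket of DTBM-SEGPHOS decides which face of the prochiral enol ether lies on rhodium (pure catalyst control, since 11 is achiral). The step needs 6-endo over 5-exo regioselectivity, secured by the 1,1-disubstitution (rhodium avoids the tertiary carbon that bears O1 and the aryl group, and reductive elimination to a quaternary centre is slow) and by the enol ether polarisation that makes C2 the hydride acceptor, and it needs reductive elimination to outrun decarbonylation and beta-aryloxy elimination, for which the bulky electron-rich ligand and the non-coordinating borate anion are chosen. The alkene has no allylic hydrogen and so cannot isomerise, and the neutral medium does not open the base-sensitive flavanone, so the C2 configuration should persist.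

**Compound list**
1 | methyl 4-hydroxy-3-iodobenzoate | COC(=O)c1ccc(O)c(I)c1 | starting material
2 | 1-ethynyl-4-methoxybenzene | C#Cc1ccc(OC)cc1 | starting material
3 | methyl 4-hydroxy-3-[(4-methoxyphenyl)ethynyl]benzoate | COC(=O)c1ccc(O)c(C#Cc2ccc(OC)cc2)c1 | intermediate
4 | methyl 2-(4-methoxyphenyl)-1-benzofuran-5-carboxylate | COC(=O)c1ccc2oc(-c3ccc(OC)cc3)cc2c1 | intermediate
5 | 2-(4-methoxyphenyl)-1-benzofuran-5-carboxylic acid | OC(=O)c1ccc2oc(-c3ccc(OC)cc3)cc2c1 | intermediate
6 | 2-bromo-5-methoxyphenol | COc1ccc(Br)c(O)c1 | starting material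
7 | 2-bromo-5-methoxyphenyl 2-(4-methoxyphenyl)-1-benzofuran-5-carboxylate | COc1ccc(Br)c(OC(=O)c2ccc3oc(-c4ccc(OC)cc4)cc3c2)c1 | intermediate
8 | 5-[1-(2-bromo-5-methoxyphenoxy)ethenyl]-2-(4-methoxyphenyl)-1-benzofuran | COc1ccc(Br)c(OC(=C)c2ccc3oc(-c4ccc(OC)cc4)cc3c2)c1 | intermediate
9 | [4-methoxy-2-({1-[2-(4-methoxyphenyl)-1-benzofuran-5-yl]ethenyl}oxy)phenyl]lithium | [Li]c1ccc(OC)cc1OC(=C)c1ccc2oc(-c3ccc(OC)cc3)cc2c1 | intermediate
10 | lithium (dimethylamino)[4-methoxy-2-({1-[2-(4-methoxyphenyl)-1-benzofuran-5-yl]ethenyl}oxy)phenyl]methanolate (racemic) | CN(C)C(O[Li])c1ccc(OC)cc1OC(=C)c1ccc2oc(-c3ccc(OC)cc3)cc2c1 | intermediate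
11 | 4-methoxy-2-({1-[2-(4-methoxyphenyl)-1-benzofuran-5-yl]ethenyl}oxy)benzaldehyde | O=Cc1ccc(OC)cc1OC(=C)c1ccc2oc(-c3ccc(OC)cc3)cc2c1 | intermediate
12 | (2S)-7-methoxy-2-[2-(4-methoxyphenyl)-1-benzofuran-5-yl]-2,3-dihydro-4H-chromen-4-one | COc1ccc(-c2cc3cc([C@@H]4CC(=O)c5ccc(OC)cc5O4)ccc3o2)cc1 | target

Total step count: 6. Longest linear sequence: 6 (steps 1 to 6).

**Steps most likely to fail**

Step 6.
- What may go wrong: decarbonylation of the acyl rhodium hydride, 5-exo instead of 6-endo closure, or beta-aryloxy elimination from the alkyl rhodium stage. The cationic metal may also act only as a Lewis acid and trigger a carbonyl-ene type closure, or facial selectivity may be poor.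
- Fallback (known chemistry): it sets out from 2 and comes back at 12.
- Commercial 4-bromo-2-iodophenol and 2 would be joined under the conditions of step 1, the C-I bond reacting first, to give 5-bromo-2-(4-methoxyphenyl)-1-benzofuran F1.
- Bromine-lithium exchange (n-BuLi, THF, -78 °C), B(OiPr)3 and dilute HCl would give [2-(4-methoxyphenyl)-1-benzofuran-5-yl]boronic acid F2.
- Enantioselective 1,4-addition of F2 to commercial 7-methoxy-4H-chromen-4-one would then give 12 directly. Conditions would be Pd(OCOCF3)2, the t-BuPyOX ligand of the proper hand, NH4PF6, H2O, ClCH2CH2Cl, 60 °C, or a rhodium catalyst with a chiral bisphosphine.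
- This is a known route to 2-arylchroman-4-ones of high enantiomeric purity. Here the C2-aryl bond, not ring C, is made last.

Step 4.
- What may go wrong: sluggish methylenation of the conjugated, ortho-substituted aryl ester, loss of aryloxide from the titanium adduct, or hydrolysis of the enol ether during purification.
- Fallback: the alkene is kept and the aryl-alkene bond is made instead. It sets out from 2, by way of 5-bromo-2-(4-methoxyphenyl)-1-benzofuran F1 described above, and comes back at 11, so step 5 is bypassed as well.
- Commercial 2-hydroxy-4-methoxybenzaldehyde would be O-vinylated (vinyl acetate, [Ir(cod)Cl]2, Na2CO3, toluene, 100 °C) to 2-(ethenyloxy)-4-methoxybenzaldehyde F3.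
- A Heck reaction of F1 with F3 under cationic-pathway conditions (Pd(OAc)2, dppp, Et3N, [Et3NH][BF4], DMSO, 110 °C) should give 11. These conditions direct the aryl group to the oxygen-bearing alkene carbon.

Step 5.
- What may go wrong: protonation or butylation of the aryllithium, its intramolecular addition to the enol ether, or loss of the enol ether on work-up.
- Fallback: the aldehyde carbon is carried from the start at the alcohol level. It sets out from 5 and comes back at 11.
- Commercial 2-hydroxy-4-methoxybenzaldehyde would be reduced (NaBH4, MeOH, 0 °C) to 2-(hydroxymethyl)-5-methoxyphenol F4.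
- F4 would be silylated at the primary alcohol (TBSCl, imidazole, CH2Cl2, 0 °C) to 2-({[tert-butyl(dimethyl)silyl]oxy}methyl)-5-methoxyphenol F5.
- Steglich esterification of F5 with 5 would give the aryl ester F6.
- Petasis methylenation as in step 4 would give the silyl-protected enol ether F7.
- TBAF in THF would free [4-methoxy-2-({1-[2-(4-methoxyphenyl)-1-benzofuran-5-yl]ethenyl}oxy)phenyl]methanol F8.
- MnO2 in CH2Cl2 would oxidise the benzylic alcohol of F8 to 11 under neutral conditions.

**Further compounds**
F1 | step 6 | 5-bromo-2-(4-methoxyphenyl)-1-benzofuran | COc1ccc(-c2cc3cc(Br)ccc3o2)cc1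
F2 | step 6 | [2-(4-methoxyphenyl)-1-benzofuran-5-yl]boronic acid | COc1ccc(-c2cc3cc(B(O)O)ccc3o2)cc1
F3 | step 4 | 2-(ethenyloxy)-4-methoxybenzaldehyde | C=COc1cc(OC)ccc1C=O
F4 | step 5 | 2-(hydroxymethyl)-5-methoxyphenol | COc1ccc(CO)c(O)c1
F5 | step 5 | 2-({[tert-butyl(dimethyl)silyl]oxy}methyl)-5-methoxyphenol | COc1ccc(CO[Si](C)(C)C(C)(C)C)c(O)c1
F6 | step 5 | 2-({[tert-butyl(dimethyl)silyl]oxy}methyl)-5-methoxyphenyl 2-(4-methoxyphenyl)-1-benzofuran-5-carboxylate | COc1ccc(CO[Si](C)(C)C(C)(C)C)c(OC(=O)c2ccc3oc(-c4ccc(OC)cc4)cc3c2)c1
F7 | step 5 | tert-butyl{[4-methoxy-2-({1-[2-(4-methoxyphenyl)-1-benzofuran-5-yl]ethenyl}oxy)phenyl]methoxy}dimethylsilane | COc1ccc(CO[Si](C)(C)C(C)(C)C)c(OC(=C)c2ccc3oc(-c4ccc(OC)cc4)cc3c2)c1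
F8 | step 5 | [4-methoxy-2-({1-[2-(4-methoxyphenyl)-1-benzofuran-5-yl]ethenyl}oxy)phenyl]methanol | COc1ccc(CO)c(OC(=C)c2ccc3oc(-c4ccc(OC)cc4)cc3c2)c1
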